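The chain is numbered C1 (diene CH2) to C14 (ester carbinol). Everything rests on cutting both bonds to the C9 ketone carbon, which sits between the C8 methylene (β to the C7 carbinol) and the C10 carbinol in an open chain with no ring. In one flask a lithiated 2-silyl-1,3-dithiane opens the C7–C8 epoxide at C8, silicon moves from C9 to O7, and the new C9 anion is acylated by the C10 Weinreb amide. The precursors are the (5S,7R) C4–C8 epoxide carrying triethylsilyl ethers at O4 and O5 and the (11S,12S,14R) C10–C14 amide with O11 silylated and O14 as 4-methoxybenzyl ether; the epoxy dienoic acid is attached last.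

Key step: step 15

Remarks:
- TES = triethylsilyl, TBS = tert-butyldimethylsilyl, PMB = 4-methoxybenzyl. Locants C4–C14 in names of chain intermediates follow the target numbering above.
- Assumption: (R)-pent-4-yn-2-ol is bought; it is otherwise one step from (R)-propylene oxide and lithium acetylide.
- O4 carries a primary TES ether and O14 the only PMB ether, so that C4 and O14 can be unmasked at different times. Two PMB ethers could not be told apart, and oxidative PMB removal next to the finished diene is avoided.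
- The configurations of the coupling partners were derived atom by atom from the target: (R)-2-methylglycidol gives 5S, and the amide is (2S,3S,5R).

**Part A: dithiane linchpin**

Step 1
Reactants: 1 1,3-dithiane
Product: 3 2-(tert-butyldimethylsilyl)-1,3-dithiane, via 2-lithio-1,3-dithiane 2 (not isolated)
Conditions: n-BuLi, THF, −30 °C; TBSCl, −78 °C → rt
Reagents that add atoms: tert-butyldimethylsilyl chloride, CC(C)(C)[Si](C)(C)Cl
Why: Deprotonation at C2 of the dithiane and C-silylation of the anion is the standard preparation of this linchpin.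

**Part B: C4–C8 epoxide**

Step 2
Reactants: 4 (R)-2-methylglycidol
Product: 5 (2S)-2-methylpent-4-ene-1,2-diol
Conditions: CH2=CHMgBr (3 equiv), CuI (10 mol%), THF, −30 → 0 °C; aq NH4Cl
Reagents that add atoms: vinylmagnesium bromide, C=C[Mg]Br
Why: Copper-catalysed Grignard opening of the magnesium alkoxide of the glycidol should occur at the unsubstituted epoxide carbon (first equivalent consumed by the hydroxyl), leaving the quaternary center, the future C5, untouched.

Step 3
Reactants: 5 (2S)-2-methylpent-4-ene-1,2-diol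
Product: 6 (4S)-4-methyl-4,5-bis(triethylsilyloxy)pent-1-ene
Conditions: TESOTf (2.4 equiv), 2,6-lutidine, CH2Cl2, −78 → 0 °C
Reagents that add atoms: triethylsilyl trifluoromethanesulfonate, CC[Si](CC)(CC)OS(=O)(=O)C(F)(F)F
Why: A silyl triflate with a hindered pyridine base silylates both the primary and the tertiary hydroxyl without touching the stereocenter.

Step 4
Reactants: 6 (4S)-4-methyl-4,5-bis(triethylsilyloxy)pent-1-ene
Product: 7 2-[(2S)-2-methyl-2,3-bis(triethylsilyloxy)propyl]oxirane, both epimers at the oxirane carbon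
Conditions: mCPBA, NaHCO3, CH2Cl2, 0 °C → rt
Reagents that add atoms: 3-chloroperbenzoic acid, OOC(=O)c1cccc(Cl)c1
Why: Prilezhaev epoxidation of the terminal alkene; the remote quaternary center offers no useful facial bias, so both C7 epimers are expected in similar amounts and are resolved in the next step.

Step 5
Reactants: 7 2-[(2S)-2-methyl-2,3-bis(triethylsilyloxy)propyl]oxirane, both epimers
Product: 8 (2R)-2-[(2S)-2-methyl-2,3-bis(triethylsilyloxy)propyl]oxirane (C4–C8 epoxide, 5S,7R)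
Conditions: (R,R)-(salen)Co(OAc) (1 mol%; salen = N,N′-bis(3,5-di-tert-butylsalicylidene)-1,2-cyclohexanediamine dianion), H2O (0.55 equiv), THF, 0 °C → rt
Reagents that add atoms: none
Why: Hydrolytic kinetic resolution: the (R,R)-configured complex of trivalent cobalt should hydrolyse the (7S)-epoxide much faster than the (7R)-epoxide, following the usual sense for alkyl-substituted terminal epoxides, so C7 is fixed by the catalyst and the surviving epoxide is separated from the diol by chromatography.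

**Part C: C10–C14 Weinreb amide**

Step 6
Reactants: 9 (R)-pent-4-yn-2-ol
Product: 10 1-methoxy-4-({[(2R)-pent-4-yn-2-yl]oxy}methyl)benzene
Conditions: NaH, PMBCl, Bu4NI (cat.), THF–DMF, 0 °C → rt
Reagents that add atoms: 4-methoxybenzyl chloride, COc1ccc(CCl)cc1
Why: Williamson etherification of the secondary alkoxide protects O14 without touching the stereocenter, the future C14.

Step 7
Reactants: 10 1-methoxy-4-({[(2R)-pent-4-yn-2-yl]oxy}methyl)benzene
Product: 12 (5R)-5-[(4-methoxybenzyl)oxy]hex-2-yn-1-ol, via lithium acetylide 11 (not isolated)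
Conditions: n-BuLi, THF, −78 °C; (CH2O)n, −78 °C → rt
Reagents that add atoms: formaldehyde (from paraformaldehyde), C=O
Why: Addition of the lithium acetylide to formaldehyde completes the C10–C14 carbon chain as a propargylic alcohol.

Step 8
Reactants: 12 (5R)-5-[(4-methoxybenzyl)oxy]hex-2-yn-1-ol
Product: 13 (2E,5R)-5-[(4-methoxybenzyl)oxy]hex-2-en-1-ol
Conditions: NaAlH2(OCH2CH2OMe)2, THF, 0 °C → rt; aq Rochelle salt
Reagents that add atoms: none
Why: Hydroxyl-directed trans-hydroalumination of the propargylic alcohol followed by protonolysis gives the (E)-allylic alcohol.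

Step 9
Reactants: 13 (2E,5R)-5-[(4-methoxybenzyl)oxy]hex-2-en-1-ol
Product: 14 [(2R,3R)-3-{(2R)-2-[(4-methoxybenzyl)oxy]propyl}oxiran-2-yl]methanol
Conditions: Ti(OiPr)4 (10 mol%), D-(−)-diethyl tartrate (12 mol%), t-BuOOH, 4 Å molecular sieves, CH2Cl2, −20 °C
Reagents that add atoms: tert-butyl hydroperoxide, CC(C)(C)OO
Why: Sharpless asymmetric epoxidation under reagent control: with the D-(−)-tartrate an (E)-allylic alcohol should give the (2R,3R)-epoxy alcohol, which fixes C11 and, after inversion in the next step, C12.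

Step 10
Reactants: 14 [(2R,3R)-3-{(2R)-2-[(4-methoxybenzyl)oxy]propyl}oxiran-2-yl]methanol
Product: 15 (2S,3S,5R)-5-[(4-methoxybenzyl)oxy]-3-methylhexane-1,2-diol
Conditions: Me3Al (3 equiv), hexane–CH2Cl2, 0 °C → rt; aq Rochelle salt
Reagents that add atoms: trimethylaluminium, C[Al](C)C
Why: Trimethylaluminium opens 3-alkyl-2,3-epoxy alcohols through the aluminium alkoxide by methyl transfer to C3 with inversion, which places the C12 methyl anti to the C11 hydroxyl and gives the 1,2-diol.

Step 11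
Reactants: 15 (2S,3S,5R)-5-[(4-methoxybenzyl)oxy]-3-methylhexane-1,2-diol
Product: 16 (2S,3S,5R)-1,2-bis(tert-butyldimethylsilyloxy)-5-[(4-methoxybenzyl)oxy]-3-methylhexane
Conditions: TBSOTf (2.5 equiv), 2,6-lutidine, CH2Cl2, −78 → 0 °C
Reagents that add atoms: tert-butyldimethylsilyl trifluoromethanesulfonate, CC(C)(C)[Si](C)(C)OS(=O)(=O)C(F)(F)F
Why: Exhaustive silylation of the diol with the silyl triflate is routine and leaves the PMB ether intact.

Step 12
Reactants: 16 (2S,3S,5R)-1,2-bis(tert-butyldimethylsilyloxy)-5-[(4-methoxybenzyl)oxy]-3-methylhexane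
Product: 17 (2S,3S,5R)-2-(tert-butyldimethylsilyloxy)-5-[(4-methoxybenzyl)oxy]-3-methylhexan-1-ol
Conditions: HF·pyridine, pyridine, THF, 0 °C → rt
Reagents that add atoms: none
Why: Buffered hydrogen fluoride cleaves the unhindered primary silyl ether much faster than the secondary one next to the branched carbon, and under these non-basic conditions no silyl migration is expected.

Step 13
Reactants: 17 (2S,3S,5R)-2-(tert-butyldimethylsilyloxy)-5-[(4-methoxybenzyl)oxy]-3-methylhexan-1-ol
Product: 18 (2S,3S,5R)-2-(tert-butyldimethylsilyloxy)-5-[(4-methoxybenzyl)oxy]-3-methylhexanoic acid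
Conditions: TEMPO (0.2 equiv), PhI(OAc)2 (2.2 equiv), MeCN–H2O, rt
Reagents that add atoms: water, O
Why: Nitroxyl-catalysed oxidation takes the primary alcohol through the aldehyde hydrate to the acid under near-neutral conditions that should not epimerise the silyloxy-bearing C11 or harm the PMB ether.

Step 14
Reactants: 18 (2S,3S,5R)-2-(tert-butyldimethylsilyloxy)-5-[(4-methoxybenzyl)oxy]-3-methylhexanoic acid
Product: 19 (2S,3S,5R)-2-(tert-butyldimethylsilyloxy)-N-methoxy-5-[(4-methoxybenzyl)oxy]-N,3-dimethylhexanamide (C10–C14 Weinreb amide)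
Conditions: MeNH(OMe)·HCl, EDC·HCl, HOBt, i-Pr2NEt, CH2Cl2, 0 °C → rt
Reagents that add atoms: N,O-dimethylhydroxylamine hydrochloride, CNOC.Cl
Why: Carbodiimide-mediated amide coupling through the hydroxybenzotriazole ester gives the Weinreb amide without loss of the C11 configuration.

**Key step**

Step 15
Reactants: 3 2-(tert-butyldimethylsilyl)-1,3-dithiane; 8 (2R)-2-[(2S)-2-methyl-2,3-bis(triethylsilyloxy)propyl]oxirane; 19 C10–C14 Weinreb amide
Product: 24 (2S,3S,5R)-2-(tert-butyldimethylsilyloxy)-1-{2-[(2R,4S)-2-(tert-butyldimethylsilyloxy)-4-methyl-4,5-bis(triethylsilyloxy)pentyl]-1,3-dithian-2-yl}-5-[(4-methoxybenzyl)oxy]-3-methylhexan-1-one (C4–C14 chain; C9 dithiane; C10 ketone), via lithiated silyl dithiane 20 (not isolated), via C7 lithium alkoxide 21 (not isolated), via C9 relay carbanion 22 (not isolated), via lithium hemiaminal adduct 23 (not isolated)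
Conditions: t-BuLi, Et2O, −78 → −45 °C; 8, Et2O, −78 → −25 °C; 19, HMPA, THF, −78 → −20 °C; aq NH4Cl
Reagents that add atoms: none
Why: The lithiated silyl dithiane 20 should open epoxide 8 only at the unsubstituted C8 to give alkoxide 21, which is stable in ether; adding amide 19 together with HMPA then triggers the 1,4-Brook shift of silicon from C9 to O7, and the resulting carbanion 22 adds to the amide carbonyl to give the chelated adduct 23, which releases ketone 24 on aqueous quench. The closest known chemistry is the solvent-controlled three-component anion relay coupling of 2-silyl-1,3-dithianes with two electrophiles, combined with the Weinreb ketone synthesis using 2-lithio-1,3-dithianes. No ring is closed and no stereocenter is formed: C5 and C7 come from 8, and C11, C12 and C14 from 19. The step needs attack at C8 only (secured by the terminal epoxide), silyl transfer before any acylation (secured by withholding HMPA until 19 is present), a single addition (secured by the stable N-methoxy-N-methyl tetrahedral adduct) and acylation faster than deprotonation at C11 (favoured at −78 °C by the hindered, silyloxy-bearing C11–H).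

**Part D: from the coupled ketone to the C1–C14 ketone alcohol**

Step 16
Reactants: 24 C4–C14 dithiane ketone
Product: 25 (10R)-alcohol of 24 (5S,7R,10R,11S,12S,14R; O4,O5-bis-TES; O7,O11-bis-TBS; O14-PMB; C9 dithiane)
Conditions: i-Bu2AlH, toluene, −78 °C; aq Rochelle salt
Reagents that add atoms: none
Why: Felkin–Anh reduction: with the C11 silyloxy group anti to the incoming hydride and chelation disfavoured by the bulky silyl ether, hydride should add to the face that gives the 10,11-syn diol derivative, that is 10R.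

Step 17
Reactants: 25 (10R)-alcohol
Product: 26 O10-TES ether of 25
Conditions: TESOTf, 2,6-lutidine, CH2Cl2, −78 → 0 °C
Reagents that add atoms: triethylsilyl trifluoromethanesulfonate, CC[Si](CC)(CC)OS(=O)(=O)C(F)(F)F
Why: The silyl triflate is reactive enough to silylate the hindered C10 hydroxyl flanked by the dithiane, and a TES group here keeps the last deprotection mild.

Step 18
Reactants: 26 O10-TES ether
Product: 27 C4 primary alcohol (O5-TES, O7-TBS, O10-TES, O11-TBS, O14-PMB, C9 dithiane)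
Conditions: PPTS (0.2 equiv), MeOH–CH2Cl2 (1:4), 0 °C
Reagents that add atoms: none
Why: Mild acid methanolysis removes the primary TES ether far faster than the tertiary TES ether at O5, the hindered secondary TES ether at O10 or the TBS ethers, and acid conditions avoid silyl migration from O5 to O4.

Step 19
Reactants: 27 C4 primary alcohol
Product: 28 C4 aldehyde (5S,7R,10R,11S,12S,14R)
Conditions: SO3·pyridine, DMSO, i-Pr2NEt, CH2Cl2, 0 °C
Reagents that add atoms: none
Why: Parikh–Doering oxidation tolerates the dithiane and the silyl ethers, and the aldehyde has no α-hydrogen, so it cannot epimerise or eliminate.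

Step 20
Reactants: 28 C4 aldehyde
Product: 29 (3E)-enal (C2 aldehyde, C3 methyl, C3=C4; O14-PMB; C9 dithiane)
Conditions: Ph3P=C(CH3)CHO (3 equiv), toluene, 100 °C
Reagents that add atoms: 2-(triphenylphosphoranylidene)propanal, CC(C=O)=P(c1ccccc1)(c1ccccc1)c1ccccc1
Why: Wittig olefination with the stabilised formyl ylide should give the (E)-trisubstituted enal, since the bulky C5 substituent and the formyl group end up trans.

Step 21
Reactants: 29 (3E)-enal
Product: 30 (3E)-enal with free C14 hydroxyl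
Conditions: DDQ (1.3 equiv), CH2Cl2–pH 7 buffer, 0 °C
Reagents that add atoms: none
Why: Oxidative cleavage of the single PMB ether is done at the enal stage, before any conjugated diene exists, with buffered quinone at 0 °C to spare the dithiane.

Step 22
Reactants: 30 (3E)-enal with free C14 hydroxyl
Product: 31 (3E)-1,3-diene (C1–C14; C14 hydroxyl free; C9 dithiane; O5,O10-bis-TES; O7,O11-bis-TBS)
Conditions: Ph3PCH3Br, KN(SiMe3)2, THF, 0 °C; then 30, −78 → 0 °C
Reagents that add atoms: methyltriphenylphosphonium bromide, C[P+](c1ccccc1)(c1ccccc1)c1ccccc1.[Br-]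
Why: Wittig methylenation of the enal by 1,2-addition, with excess ylide to allow for the free hydroxyl, completes the diene while C9 is still masked and therefore cannot enolise or eliminate.

Step 23
Reactants: 31 (3E)-1,3-diene dithiane
Product: 32 C1–C14 ketone alcohol (C9 ketone; C14 hydroxyl free; 5S,7R,10R,11S,12S,14R)
Conditions: MeI, CaCO3, MeCN–H2O (9:1), 40 °C
Reagents that add atoms: water, O
Why: Alkylative hydrolysis of the dithiane (S-methylation, then water) is neutral and uses no electrophile that attacks the diene or the silyl ethers.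

**Part E: epoxy dienoic acid**

Step 24
Reactants: 33 3-methylbutanal
Product: 34 ethyl (2E)-5-methylhex-2-enoate
Conditions: (EtO)2P(O)CH2CO2Et, LiCl, DBU, MeCN, rt
Reagents that add atoms: triethyl phosphonoacetate, CCOC(=O)CP(=O)(OCC)OCC
Why: Horner–Wadsworth–Emmons olefination under mild amine/lithium chloride conditions gives the (E)-enoate without aldol self-condensation of the aldehyde.

Step 25
Reactants: 34 ethyl (2E)-5-methylhex-2-enoate
Product: 35 (2E)-5-methylhex-2-en-1-ol
Conditions: i-Bu2AlH, CH2Cl2, −78 °C; aq Rochelle salt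
Reagents that add atoms: none
Why: 1,2-Reduction of the enoate by the aluminium hydride gives the allylic alcohol.

Step 26
Reactants: 35 (2E)-5-methylhex-2-en-1-ol
Product: 36 [(2R,3R)-3-(2-methylpropyl)oxiran-2-yl]methanol
Conditions: Ti(OiPr)4 (10 mol%), D-(−)-diethyl tartrate (12 mol%), t-BuOOH, 4 Å molecular sieves, CH2Cl2, −20 °C
Reagents that add atoms: tert-butyl hydroperoxide, CC(C)(C)OO
Why: Sharpless asymmetric epoxidation of the (E)-allylic alcohol with the D-(−)-tartrate should give the (2R,3R)-trans-epoxide, which sets both epoxide centers of the acid.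

Step 27
Reactants: 36 [(2R,3R)-3-(2-methylpropyl)oxiran-2-yl]methanol
Product: 37 (2S,3R)-3-(2-methylpropyl)oxirane-2-carbaldehyde
Conditions: SO3·pyridine, DMSO, i-Pr2NEt, CH2Cl2, 0 °C
Reagents that add atoms: none
Why: Parikh–Doering oxidation gives the epoxy aldehyde without epimerisation of the oxirane carbon (the descriptor changes only by priority); the aldehyde is used at once.

Step 28
Reactants: 38 2,3-dihydrofuran
Product: 40 ethyl (2E)-6-hydroxy-2-methylhex-2-enoate, via tetrahydrofuran-2-ol 39 (not isolated)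
Conditions: 0.2 M aq HCl, 0 °C → rt; NaHCO3; then Ph3P=C(CH3)CO2Et, CH2Cl2, rt
Reagents that add atoms: water, O; ethyl 2-(triphenylphosphoranylidene)propanoate, CCOC(=O)C(C)=P(c1ccccc1)(c1ccccc1)c1ccccc1
Why: Acid hydration of the enol ether gives the lactol, whose open-chain aldehyde is trapped by the stabilised ylide in an (E)-selective Wittig reaction.

Step 29
Reactants: 40 ethyl (2E)-6-hydroxy-2-methylhex-2-enoate
Product: 41 ethyl (2E)-2-methyl-6-[(1-phenyl-1H-tetrazol-5-yl)sulfanyl]hex-2-enoate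
Conditions: 1-phenyl-1H-tetrazole-5-thiol, PPh3, DIAD, THF, 0 °C → rt
Reagents that add atoms: 1-phenyl-1H-tetrazole-5-thiol, Sc1nnnn1-c1ccccc1
Why: Mitsunobu substitution of the primary alcohol by the acidic heteroaryl thiol gives the sulfide.

Step 30
Reactants: 41 tetrazolyl sulfide
Product: 42 ethyl (2E)-2-methyl-6-[(1-phenyl-1H-tetrazol-5-yl)sulfonyl]hex-2-enoate
Conditions: H2O2 (30%), (NH4)6Mo7O24·4H2O (10 mol%), EtOH, 0 °C → rt
Reagents that add atoms: hydrogen peroxide, OO
Why: Molybdate-catalysed peroxide oxidation converts the sulfide into the sulfone and does not epoxidise the electron-poor enoate.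

Step 31
Reactants: 42 tetrazolyl sulfone; 37 (2S,3R)-3-(2-methylpropyl)oxirane-2-carbaldehyde
Product: 43 ethyl (2E,6E)-2-methyl-7-[(2R,3R)-3-(2-methylpropyl)oxiran-2-yl]hepta-2,6-dienoate
Conditions: KN(SiMe3)2 added to 42 + 37, DME, −60 °C → rt
Reagents that add atoms: none
Why: Julia–Kocienski olefination of the phenyltetrazolyl sulfone with potassium base in DME should form the C6=C7 bond with E geometry, and the epoxide is not touched because the carbanion sits on the sulfone partner.

Step 32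
Reactants: 43 epoxy dienoate ester
Product: 44 (2E,6E)-2-methyl-7-[(2R,3R)-3-(2-methylpropyl)oxiran-2-yl]hepta-2,6-dienoic acid
Conditions: LiOH, THF–MeOH–H2O, rt; then dilute HCl to pH 4–5, 0 °C
Reagents that add atoms: lithium hydroxide, [Li+].[OH-]
Why: Saponification of the ethyl ester proceeds under conditions to which a vinyl epoxide is stable, and the acidification is kept brief and cold.

**Part F: union and deprotection**

Step 33
Reactants: 44 epoxy dienoic acid; 32 C1–C14 ketone alcohol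
Product: 46 C14 ester of 32 with 44 (O5,O10-bis-TES; O7,O11-bis-TBS), via mixed anhydride 45 (not isolated)
Conditions: 44, 2,4,6-trichlorobenzoyl chloride, Et3N, toluene, rt; then 32, DMAP, rt
Reagents that add atoms: none
Why: Yamaguchi esterification acylates the only free hydroxyl (C14) through the mixed anhydride with retention at C14, and the α-methyl enoate is not prone to isomerisation under these conditions.

Step 34
Reactants: 46 tetrasilyl ester
Product: 47 (2R,4S,5S,6R,9R,11S,12E)-5,6,9,11-tetrahydroxy-4,11,13-trimethyl-7-oxopentadeca-12,14-dien-2-yl (2E,6E)-2-methyl-7-[(2R,3R)-3-(2-methylpropyl)oxiran-2-yl]hepta-2,6-dienoate (CNP0145465.1)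
Conditions: (Me2N)3S[Me3SiF2], DMF–H2O (10:1), 0 °C → rt
Reagents that add atoms: none
Why: Fluoride-mediated cleavage of the two TES and two TBS ethers with the mild, nearly neutral difluorosilicate in wet DMF should spare the vinyl epoxide, the dienyl tertiary alcohol, the ester and the hydroxy ketone.

**Compound list**

1 | 1,3-dithiane | C1CSCSC1 | starting material
2 | 2-lithio-1,3-dithiane | [Li]C1SCCCS1 | intermediate
3 | 2-(tert-butyldimethylsilyl)-1,3-dithiane | CC(C)(C)[Si](C)(C)C1SCCCS1 | intermediate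
4 | (R)-2-methylglycidol | OC[C@]1(C)CO1 | starting material
5 | (2S)-2-methylpent-4-ene-1,2-diol | OC[C@@](C)(O)CC=C | intermediate
6 | (4S)-4-methyl-4,5-bis(triethylsilyloxy)pent-1-ene | CC[Si](CC)(CC)OC[C@@](C)(O[Si](CC)(CC)CC)CC=C | intermediate
7 | 2-[(2S)-2-methyl-2,3-bis(triethylsilyloxy)propyl]oxirane, both epimers at the oxirane carbon | CC[Si](CC)(CC)OC[C@@](C)(O[Si](CC)(CC)CC)CC1CO1 | intermediate
8 | (2R)-2-[(2S)-2-methyl-2,3-bis(triethylsilyloxy)propyl]oxirane | CC[Si](CC)(CC)OC[C@@](C)(O[Si](CC)(CC)CC)C[C@@H]1CO1 | intermediate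
9 | (R)-pent-4-yn-2-ol | C#CC[C@@H](C)O | starting material
10 | 1-methoxy-4-({[(2R)-pent-4-yn-2-yl]oxy}methyl)benzene | C#CC[C@@H](C)OCc1ccc(OC)cc1 | intermediate
11 | lithium acetylide of 10 | [Li]C#CC[C@@H](C)OCc1ccc(OC)cc1 | intermediate
12 | (5R)-5-[(4-methoxybenzyl)oxy]hex-2-yn-1-ol | OCC#CC[C@@H](C)OCc1ccc(OC)cc1 | intermediate
13 | (2E,5R)-5-[(4-methoxybenzyl)oxy]hex-2-en-1-ol | OC/C=C/C[C@@H](C)OCc1ccc(OC)cc1 | intermediate
14 | [(2R,3R)-3-{(2R)-2-[(4-methoxybenzyl)oxy]propyl}oxiran-2-yl]methanol | OC[C@H]1O[C@@H]1C[C@@H](C)OCc1ccc(OC)cc1 | intermediate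
15 | (2S,3S,5R)-5-[(4-methoxybenzyl)oxy]-3-methylhexane-1,2-diol | OC[C@@H](O)[C@@H](C)C[C@@H](C)OCc1ccc(OC)cc1 | intermediate
16 | (2S,3S,5R)-1,2-bis(tert-butyldimethylsilyloxy)-5-[(4-methoxybenzyl)oxy]-3-methylhexane | CC(C)(C)[Si](C)(C)OC[C@@H](O[Si](C)(C)C(C)(C)C)[C@@H](C)C[C@@H](C)OCc1ccc(OC)cc1 | intermediate
17 | (2S,3S,5R)-2-(tert-butyldimethylsilyloxy)-5-[(4-methoxybenzyl)oxy]-3-methylhexan-1-ol | OC[C@@H](O[Si](C)(C)C(C)(C)C)[C@@H](C)C[C@@H](C)OCc1ccc(OC)cc1 | intermediate
18 | (2S,3S,5R)-2-(tert-butyldimethylsilyloxy)-5-[(4-methoxybenzyl)oxy]-3-methylhexanoic acid | OC(=O)[C@@H](O[Si](C)(C)C(C)(C)C)[C@@H](C)C[C@@H](C)OCc1ccc(OC)cc1 | intermediate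
19 | (2S,3S,5R)-2-(tert-butyldimethylsilyloxy)-N-methoxy-5-[(4-methoxybenzyl)oxy]-N,3-dimethylhexanamide | CON(C)C(=O)[C@@H](O[Si](C)(C)C(C)(C)C)[C@@H](C)C[C@@H](C)OCc1ccc(OC)cc1 | intermediate
20 | 2-lithio-2-(tert-butyldimethylsilyl)-1,3-dithiane | [Li]C1(SCCCS1)[Si](C)(C)C(C)(C)C | intermediate
21 | C7 lithium alkoxide from 20 and 8 (silicon still on C9) | CC[Si](CC)(CC)OC[C@@](C)(O[Si](CC)(CC)CC)C[C@@H](O[Li])CC1(SCCCS1)[Si](C)(C)C(C)(C)C | intermediate
22 | 2-lithio-1,3-dithiane after Brook shift (O7-TBS) | CC[Si](CC)(CC)OC[C@@](C)(O[Si](CC)(CC)CC)C[C@@H](O[Si](C)(C)C(C)(C)C)CC1([Li])SCCCS1 | intermediate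
23 | lithium N-methoxy-N-methyl hemiaminal adduct of 22 and 19 | CC[Si](CC)(CC)OC[C@@](C)(O[Si](CC)(CC)CC)C[C@@H](O[Si](C)(C)C(C)(C)C)CC1(SCCCS1)C(O[Li])(N(C)OC)[C@@H](O[Si](C)(C)C(C)(C)C)[C@@H](C)C[C@@H](C)OCc1ccc(OC)cc1 | intermediate
24 | (2S,3S,5R)-2-(tert-butyldimethylsilyloxy)-1-{2-[(2R,4S)-2-(tert-butyldimethylsilyloxy)-4-methyl-4,5-bis(triethylsilyloxy)pentyl]-1,3-dithian-2-yl}-5-[(4-methoxybenzyl)oxy]-3-methylhexan-1-one | CC[Si](CC)(CC)OC[C@@](C)(O[Si](CC)(CC)CC)C[C@@H](O[Si](C)(C)C(C)(C)C)CC1(SCCCS1)C(=O)[C@@H](O[Si](C)(C)C(C)(C)C)[C@@H](C)C[C@@H](C)OCc1ccc(OC)cc1 | intermediate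
25 | (10R)-alcohol of 24 (5S,7R,10R,11S,12S,14R) | CC[Si](CC)(CC)OC[C@@](C)(O[Si](CC)(CC)CC)C[C@@H](O[Si](C)(C)C(C)(C)C)CC1(SCCCS1)[C@H](O)[C@@H](O[Si](C)(C)C(C)(C)C)[C@@H](C)C[C@@H](C)OCc1ccc(OC)cc1 | intermediate
26 | O10-TES ether of 25 | CC[Si](CC)(CC)OC[C@@](C)(O[Si](CC)(CC)CC)C[C@@H](O[Si](C)(C)C(C)(C)C)CC1(SCCCS1)[C@H](O[Si](CC)(CC)CC)[C@@H](O[Si](C)(C)C(C)(C)C)[C@@H](C)C[C@@H](C)OCc1ccc(OC)cc1 | intermediate
27 | C4 primary alcohol (O5-TES, O7-TBS, O10-TES, O11-TBS, O14-PMB, C9 dithiane) | OC[C@@](C)(O[Si](CC)(CC)CC)C[C@@H](O[Si](C)(C)C(C)(C)C)CC1(SCCCS1)[C@H](O[Si](CC)(CC)CC)[C@@H](O[Si](C)(C)C(C)(C)C)[C@@H](C)C[C@@H](C)OCc1ccc(OC)cc1 | intermediate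
28 | C4 aldehyde from 27 | O=C[C@@](C)(O[Si](CC)(CC)CC)C[C@@H](O[Si](C)(C)C(C)(C)C)CC1(SCCCS1)[C@H](O[Si](CC)(CC)CC)[C@@H](O[Si](C)(C)C(C)(C)C)[C@@H](C)C[C@@H](C)OCc1ccc(OC)cc1 | intermediate
29 | (3E)-enal (C2 aldehyde, C3 methyl; O14-PMB; C9 dithiane) | O=C/C(C)=C/[C@@](C)(O[Si](CC)(CC)CC)C[C@@H](O[Si](C)(C)C(C)(C)C)CC1(SCCCS1)[C@H](O[Si](CC)(CC)CC)[C@@H](O[Si](C)(C)C(C)(C)C)[C@@H](C)C[C@@H](C)OCc1ccc(OC)cc1 | intermediate
30 | (3E)-enal with free C14 hydroxyl | O=C/C(C)=C/[C@@](C)(O[Si](CC)(CC)CC)C[C@@H](O[Si](C)(C)C(C)(C)C)CC1(SCCCS1)[C@H](O[Si](CC)(CC)CC)[C@@H](O[Si](C)(C)C(C)(C)C)[C@@H](C)C[C@@H](C)O | intermediate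
31 | (3E)-1,3-diene, C9 dithiane, C14 hydroxyl free | C=C/C(C)=C/[C@@](C)(O[Si](CC)(CC)CC)C[C@@H](O[Si](C)(C)C(C)(C)C)CC1(SCCCS1)[C@H](O[Si](CC)(CC)CC)[C@@H](O[Si](C)(C)C(C)(C)C)[C@@H](C)C[C@@H](C)O | intermediate
32 | C1–C14 ketone alcohol (C9 ketone; O5,O10-bis-TES; O7,O11-bis-TBS; C14 hydroxyl free) | C=C/C(C)=C/[C@@](C)(O[Si](CC)(CC)CC)C[C@@H](O[Si](C)(C)C(C)(C)C)CC(=O)[C@H](O[Si](CC)(CC)CC)[C@@H](O[Si](C)(C)C(C)(C)C)[C@@H](C)C[C@@H](C)O | intermediate
33 | 3-methylbutanal | CC(C)CC=O | starting material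
34 | ethyl (2E)-5-methylhex-2-enoate | CCOC(=O)/C=C/CC(C)C | intermediate
35 | (2E)-5-methylhex-2-en-1-ol | OC/C=C/CC(C)C | intermediate
36 | [(2R,3R)-3-(2-methylpropyl)oxiran-2-yl]methanol | OC[C@H]1O[C@@H]1CC(C)C | intermediate
37 | (2S,3R)-3-(2-methylpropyl)oxirane-2-carbaldehyde | O=C[C@H]1O[C@@H]1CC(C)C | intermediate
38 | 2,3-dihydrofuran | C1CC=CO1 | starting material
39 | tetrahydrofuran-2-ol | OC1CCCO1 | intermediate
40 | ethyl (2E)-6-hydroxy-2-methylhex-2-enoate | CCOC(=O)/C(C)=C/CCCO | intermediate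
41 | ethyl (2E)-2-methyl-6-[(1-phenyl-1H-tetrazol-5-yl)sulfanyl]hex-2-enoate | CCOC(=O)/C(C)=C/CCCSc1nnnn1-c1ccccc1 | intermediate
42 | ethyl (2E)-2-methyl-6-[(1-phenyl-1H-tetrazol-5-yl)sulfonyl]hex-2-enoate | CCOC(=O)/C(C)=C/CCCS(=O)(=O)c1nnnn1-c1ccccc1 | intermediate
43 | ethyl (2E,6E)-2-methyl-7-[(2R,3R)-3-(2-methylpropyl)oxiran-2-yl]hepta-2,6-dienoate | CCOC(=O)/C(C)=C/CC/C=C/[C@H]1O[C@@H]1CC(C)C | intermediate
44 | (2E,6E)-2-methyl-7-[(2R,3R)-3-(2-methylpropyl)oxiran-2-yl]hepta-2,6-dienoic acid | OC(=O)/C(C)=C/CC/C=C/[C@H]1O[C@@H]1CC(C)C | intermediate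
45 | mixed anhydride of 44 with 2,4,6-trichlorobenzoic acid | O=C(OC(=O)c1c(Cl)cc(Cl)cc1Cl)/C(C)=C/CC/C=C/[C@H]1O[C@@H]1CC(C)C | intermediate
46 | C14 ester of 32 with 44 (O5,O10-bis-TES; O7,O11-bis-TBS) | C=C/C(C)=C/[C@@](C)(O[Si](CC)(CC)CC)C[C@@H](O[Si](C)(C)C(C)(C)C)CC(=O)[C@H](O[Si](CC)(CC)CC)[C@@H](O[Si](C)(C)C(C)(C)C)[C@@H](C)C[C@@H](C)OC(=O)/C(C)=C/CC/C=C/[C@H]1O[C@@H]1CC(C)C | intermediate
47 | (2R,4S,5S,6R,9R,11S,12E)-5,6,9,11-tetrahydroxy-4,11,13-trimethyl-7-oxopentadeca-12,14-dien-2-yl (2E,6E)-2-methyl-7-[(2R,3R)-3-(2-methylpropyl)oxiran-2-yl]hepta-2,6-dienoate | C=C/C(C)=C/[C@@](C)(O)C[C@@H](O)CC(=O)[C@H](O)[C@@H](O)[C@@H](C)C[C@@H](C)OC(=O)/C(C)=C/CC/C=C/[C@H]1O[C@@H]1CC(C)C | target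

**Step count**

Total: 34 steps (1 for the dithiane, 4 for the epoxide, 9 for the amide, 1 coupling, 8 to the ketone alcohol 32, 9 for the acid, 2 at the end).
Longest linear sequence: 20 steps from 9 (steps 6–23, then 33 and 34).

**Steps most likely to fail**

1. Step 15. The hindered relay carbanion may be protonated by the amide at C11 or may acylate too slowly, so that only the rearranged dithiane is recovered and the amide is partly epimerised. Fallback, setting out from 3, 8 and 17 and returning at 24: the relay is split into separate operations. Compound 3 is lithiated and added to 8 as in step 15, HMPA is added without a second electrophile, and aqueous quench should give the 2-substituted dithiane F1. Alcohol 17 is oxidised (SO3·pyridine, DMSO, i-Pr2NEt) to the α-silyloxy aldehyde F2. Relithiation of F1 (t-BuLi, THF–HMPA, −78 °C) and addition to the more electrophilic F2 should give the C10 carbinol mixture F3, which Dess–Martin periodinane oxidises to ketone 24.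

2. Step 20. Olefination of the neopentylic, α-silyloxy aldehyde by the weakly nucleophilic formyl ylide may be slow, so that the enal product competes for the ylide or the aldehyde decomposes on long heating. Fallback, setting out from 28 and returning at 29: the more reactive ester ylide Ph3P=C(CH3)CO2Et (toluene, 90 °C) should give the ethyl (E)-enoate F4, which cannot react further. i-Bu2AlH (CH2Cl2, −78 °C) reduces it to the allylic alcohol F5, and MnO2 (CH2Cl2, rt) oxidises F5 to enal 29.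

3. Step 34. Removal of four silyl ethers may be accompanied by retro-aldol cleavage or β-elimination across C7–C9 once O7 is free, or by fluoride opening of the vinyl epoxide. Fallback, setting out from 31 and 44 and returning at 47: the order of the last operations is changed so that C9 stays masked during desilylation. Alcohol 31 is esterified with 44 through 45 under the conditions of step 33 to give the dithiane ester F6. Bu4NF buffered with AcOH (THF, 0 °C → rt) should then remove all four silyl groups without any carbonyl present, giving the dithiane tetraol F7. MeI, CaCO3 in aqueous MeCN finally unmasks the C9 ketone to give 47.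

**Further compounds**

F1 | step 15 | 2-[(2R,4S)-2-(tert-butyldimethylsilyloxy)-4-methyl-4,5-bis(triethylsilyloxy)pentyl]-1,3-dithiane | CC[Si](CC)(CC)OC[C@@](C)(O[Si](CC)(CC)CC)C[C@@H](O[Si](C)(C)C(C)(C)C)CC1SCCCS1
F2 | step 15 | (2S,3S,5R)-2-(tert-butyldimethylsilyloxy)-5-[(4-methoxybenzyl)oxy]-3-methylhexanal | O=C[C@@H](O[Si](C)(C)C(C)(C)C)[C@@H](C)C[C@@H](C)OCc1ccc(OC)cc1
F3 | step 15 | C10 carbinol corresponding to 24, both C10 epimers | CC[Si](CC)(CC)OC[C@@](C)(O[Si](CC)(CC)CC)C[C@@H](O[Si](C)(C)C(C)(C)C)CC1(SCCCS1)C(O)[C@@H](O[Si](C)(C)C(C)(C)C)[C@@H](C)C[C@@H](C)OCc1ccc(OC)cc1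
F4 | step 20 | ethyl (2E)-enoate from 28 (C2 ester, C3 methyl; O14-PMB; C9 dithiane) | CCOC(=O)/C(C)=C/[C@@](C)(O[Si](CC)(CC)CC)C[C@@H](O[Si](C)(C)C(C)(C)C)CC1(SCCCS1)[C@H](O[Si](CC)(CC)CC)[C@@H](O[Si](C)(C)C(C)(C)C)[C@@H](C)C[C@@H](C)OCc1ccc(OC)cc1
F5 | step 20 | (2E)-allylic alcohol from F4 | OC/C(C)=C/[C@@](C)(O[Si](CC)(CC)CC)C[C@@H](O[Si](C)(C)C(C)(C)C)CC1(SCCCS1)[C@H](O[Si](CC)(CC)CC)[C@@H](O[Si](C)(C)C(C)(C)C)[C@@H](C)C[C@@H](C)OCc1ccc(OC)cc1
F6 | step 34 | C14 ester of 31 with 44 (C9 dithiane; O5,O10-bis-TES; O7,O11-bis-TBS) | C=C/C(C)=C/[C@@](C)(O[Si](CC)(CC)CC)C[C@@H](O[Si](C)(C)C(C)(C)C)CC1(SCCCS1)[C@H](O[Si](CC)(CC)CC)[C@@H](O[Si](C)(C)C(C)(C)C)[C@@H](C)C[C@@H](C)OC(=O)/C(C)=C/CC/C=C/[C@H]2O[C@@H]2CC(C)C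
F7 | step 34 | C9 dithiane of the target (O5, O7, O10, O11 free) | C=C/C(C)=C/[C@@](C)(O)C[C@@H](O)CC1(SCCCS1)[C@H](O)[C@@H](O)[C@@H](C)C[C@@H](C)OC(=O)/C(C)=C/CC/C=C/[C@H]2O[C@@H]2CC(C)C
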